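**Plan**
- Cuts: (a) the CH2–CH2 bond between C-1 of the farnesyl unit and the allylic CH2 on the methyl-bearing olefin carbon of the C5 unit on ring C-5 (allyl–allyl union, last C–C bond); (b) the oxygen on that CH2 (allylic oxidation of a prenyl group); (c) ring C-5–CH2 (enolate prenylation); (d) C-3–CH3.
- Forward: the ring is bought as the mono-dioxolane of cyclohex-2-ene-1,4-dione; methyl and prenyl are put on, the free ketone is reduced, the prenyl E-methyl is oxidised and brominated, the C15 chain is joined, and the masks come off.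
- Enabling feature: both carbons of bond (a) are primary allylic CH2 groups flanked by E-trisubstituted olefins (central bond of a 1,5-diene, a head-to-tail isoprenoid junction), four bonds from ring C-5. One can therefore be an allylmetal and the other an allyl bromide, while C-1 (C=O) is a dioxolane and C-4 (OH) a silyl ether.
- Stereochemistry: C-4 (S) and C-5 (S), cis, are set together by one Noyori hydrogenation with dynamic kinetic resolution of the enolisable C-5 centre. Two E-olefins come with farnesyl chloride, the third from E-selective SeO2 oxidation; the allylbarium coupling should retain all of them.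

Key step: step 8

Assumption: 1, 4 and 11 are bought; the sense of induction of the catalyst in step 4 is assigned by analogy with 2-methylcyclohex-2-enones, and the mirror-image catalyst would be used if the carbinol proved to be (R).
Remark: ketals carry spiro numbering (C-8 = carbonyl/carbinol carbon, C-9 = carbon bearing the chain); 15 carries target numbering.

Step 1
Reactants: 1 1,4-dioxaspiro[4.5]dec-6-en-8-one
Product: 2 7-iodo-1,4-dioxaspiro[4.5]dec-6-en-8-one
Conditions: I2, pyridine/CH2Cl2 (1:1), 0 °C → rt
Reagents that add atoms: iodine, II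
Why: α-Iodination of an enone by the pyridine/iodine method (conjugate addition of pyridine at C-6, iodination of the enolate at C-7, loss of pyridine) is reliable on 4,4-disubstituted cyclohexenones, and the dioxolane is inert to the basic medium.

Step 2
Reactants: 2 7-iodo-1,4-dioxaspiro[4.5]dec-6-en-8-one
Product: 3 7-methyl-1,4-dioxaspiro[4.5]dec-6-en-8-one
Conditions: MeB(OH)2, Pd(dppf)Cl2 (5 mol %), K2CO3, dioxane/H2O, 90 °C
Reagents that add atoms: methylboronic acid, CB(O)O
Why: Suzuki–Miyaura coupling of an α-iodoenone (fast oxidative addition at the electron-poor C–I bond) places the methyl group regiospecifically on C-7 under conditions that leave the ketal alone.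

Step 3
Reactants: 3 7-methyl-1,4-dioxaspiro[4.5]dec-6-en-8-one, 4 prenyl bromide (1-bromo-3-methylbut-2-ene)
Product: 6 rac-7-methyl-9-(3-methylbut-2-en-1-yl)-1,4-dioxaspiro[4.5]dec-6-en-8-one, via lithium enolate 5 (not isolated)
Conditions: LDA, THF, −78 °C; then 4, DMPU, −78 → −30 °C
Reagents that add atoms: none
Why: Kinetic deprotonation can occur only at C-9 (the γ-carbon is the quaternary ketal carbon), and the cross-conjugated lithium enolate should be C-alkylated by the reactive allylic bromide (SN2 enolate alkylation); the new centre is racemic here and is corrected in step 4.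

Step 4
Reactants: 6 rac-7-methyl-9-(3-methylbut-2-en-1-yl)-1,4-dioxaspiro[4.5]dec-6-en-8-one
Product: 7 (8S,9S)-7-methyl-9-(3-methylbut-2-en-1-yl)-1,4-dioxaspiro[4.5]dec-6-en-8-ol (cis)
Conditions: trans-RuCl2[(R)-tolbinap][(S,S)-dpen] (0.5 mol %), t-BuOK (0.2 equiv), H2 (8 atm), i-PrOH, 25 °C
Reagents that add atoms: none
Why: Noyori hydrogenation with the Ru(diphosphine)(diamine) catalyst is C=O-selective and leaves both olefins alone; under the basic conditions C-9 should epimerise through the enolate faster than the slow enantiomer is reduced (dynamic kinetic resolution), with the catalyst fixing the (S)-carbinol and hydride delivery anti to the 9-substituent giving the cis (8S,9S) alcohol, as in the dynamic resolution of 2-alkylcyclohexanones.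

Step 5
Reactants: 7 (8S,9S)-7-methyl-9-(3-methylbut-2-en-1-yl)-1,4-dioxaspiro[4.5]dec-6-en-8-ol
Product: 8 tert-butyldimethylsilyl ether of 7
Conditions: TBSCl, imidazole, DMAP (cat.), DMF, 40 °C
Reagents that add atoms: tert-butyldimethylsilyl chloride, CC(C)(C)[Si](C)(C)Cl
Why: Standard silylation of a secondary allylic alcohol; the ether masks the hydroxyl against the organobarium of step 8 and against intramolecular SN2′ attack on the allylic bromide.

Step 6
Reactants: 8 tert-butyldimethylsilyl ether of 7
Product: 9 (E)-4-[(8S,9S)-8-(tert-butyldimethylsilyloxy)-7-methyl-1,4-dioxaspiro[4.5]dec-6-en-9-yl]-2-methylbut-2-en-1-ol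
Conditions: SeO2 (0.3 equiv), t-BuOOH (3 equiv), CH2Cl2, 0 °C → rt
Reagents that add atoms: tert-butyl hydroperoxide (terminal oxidant; oxygen relayed through SeO2), CC(C)(C)OO
Why: Riley-type catalytic SeO2 allylic oxidation (ene reaction, then [2,3]-sigmatropic shift) hydroxylates the E-methyl of a gem-dimethyl olefin, which fixes the E geometry; the ring olefin is more hindered and deactivated by its two allylic C–O bonds, as is the proximal olefin of geranyl acetate in the same reaction.

Step 7
Reactants: 9 the (E)-allylic alcohol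
Product: 10 (E)-allylic bromide: (8S,9S)-9-[(E)-4-bromo-3-methylbut-2-en-1-yl]-8-(tert-butyldimethylsilyloxy)-7-methyl-1,4-dioxaspiro[4.5]dec-6-ene
Conditions: PPh3, CBr4, 2,6-lutidine, CH2Cl2, −20 → 0 °C
Reagents that add atoms: carbon tetrabromide, BrC(Br)(Br)Br
Why: Appel reaction (SN2 on the alkoxyphosphonium ion) converts a primary allylic alcohol into the bromide without allylic transposition or E/Z change, and the buffer protects ketal and silyl ether.

Step 8
Reactants: 10 the (E)-allylic bromide, 11 (2E,6E)-farnesyl chloride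
Product: 13 (8S,9S)-8-(tert-butyldimethylsilyloxy)-7-methyl-9-[(2E,6E,10E)-3,7,11,15-tetramethylhexadeca-2,6,10,14-tetraen-1-yl]-1,4-dioxaspiro[4.5]dec-6-ene, via farnesylbarium chloride 12 (not isolated)
Conditions: Rieke Ba (BaI2, Li, biphenyl, THF, rt); 11 (2 equiv), −78 °C; then 10 (1 equiv), THF, −78 °C
Reagents that add atoms: none
Why: Activated Ba(0) inserts into the C–Cl bond of 11 at −78 °C to give the σ-bound allylbarium 12, whose α-carbon displaces the primary allylic bromide of 10 in an SN2 manner, so the two CH2 carbons are joined directly (α,α′ coupling). The closest known reaction type is the allylbarium–allylic halide cross-coupling used for head-to-tail union of oligoprenyl units. No ring is closed and no stereocentre is formed; the two ring stereocentres are four and five bonds from the reacting carbon and are not touched. The step needs α- over γ-attack in both partners and retention of the E geometry of the farnesyl 2,3-olefin and of the olefin next to the ring. These should be secured by the barium counter-ion (slow 1,3-metal shift and no E/Z equilibration at −78 °C), by the unhindered primary bromide, and by adding 10 only after 11 has consumed the metal. The ring ketone and hydroxyl are present as dioxolane and silyl ether, both inert to the organobarium.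

Step 9
Reactants: 13 the coupled silyl ether ketal
Product: 15 (4S,5S)-4-hydroxy-3-methyl-5-[(2E,6E,10E)-3,7,11,15-tetramethylhexadeca-2,6,10,14-tetraen-1-yl]cyclohex-2-en-1-one (target), via hydroxy ketal 14 (not isolated)
Conditions: TBAF, THF, 0 → 40 °C; then 1 M aq. HCl, THF, 0 °C → rt
Reagents that add atoms: water, O
Why: Fluoride desilylation is done while the ketone is still masked, then dilute acid hydrolyses the allylic dioxolane through its allyl-stabilised oxocarbenium ion (acetal hydrolysis); the free γ-hydroxy enone never meets base, and neither C-4 nor C-5 can epimerise under these conditions.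

**Compound list**
1 | 1,4-dioxaspiro[4.5]dec-6-en-8-one | O=C1C=CC2(CC1)OCCO2 | starting material
2 | 7-iodo-1,4-dioxaspiro[4.5]dec-6-en-8-one | O=C1C(I)=CC2(CC1)OCCO2 | intermediate
3 | 7-methyl-1,4-dioxaspiro[4.5]dec-6-en-8-one | CC1=CC2(CCC1=O)OCCO2 | intermediate
4 | prenyl bromide (1-bromo-3-methylbut-2-ene) | CC(C)=CCBr | starting material
5 | lithium enolate of 3 (lithium 7-methyl-1,4-dioxaspiro[4.5]deca-6,8-dien-8-olate) | [Li]OC1=CCC2(OCCO2)C=C1C | intermediate
6 | rac-7-methyl-9-(3-methylbut-2-en-1-yl)-1,4-dioxaspiro[4.5]dec-6-en-8-one | CC1=CC2(CC(CC=C(C)C)C1=O)OCCO2 | intermediate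
7 | (8S,9S)-7-methyl-9-(3-methylbut-2-en-1-yl)-1,4-dioxaspiro[4.5]dec-6-en-8-ol (cis) | CC(C)=CC[C@H]1CC2(OCCO2)C=C(C)[C@H]1O | intermediate
8 | tert-butyldimethylsilyl ether of 7 | CC(C)=CC[C@H]1CC2(OCCO2)C=C(C)[C@H]1O[Si](C)(C)C(C)(C)C | intermediate
9 | (E)-4-[(8S,9S)-8-(tert-butyldimethylsilyloxy)-7-methyl-1,4-dioxaspiro[4.5]dec-6-en-9-yl]-2-methylbut-2-en-1-ol | OC/C(C)=C/C[C@H]1CC2(OCCO2)C=C(C)[C@H]1O[Si](C)(C)C(C)(C)C | intermediate
10 | (8S,9S)-9-[(E)-4-bromo-3-methylbut-2-en-1-yl]-8-(tert-butyldimethylsilyloxy)-7-methyl-1,4-dioxaspiro[4.5]dec-6-ene | BrC/C(C)=C/C[C@H]1CC2(OCCO2)C=C(C)[C@H]1O[Si](C)(C)C(C)(C)C | intermediate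
11 | (2E,6E)-farnesyl chloride | CC(C)=CCC/C(C)=C/CC/C(C)=C/CCl | starting material
12 | (2E,6E)-farnesylbarium chloride | CC(C)=CCC/C(C)=C/CC/C(C)=C/C[Ba]Cl | intermediate
13 | (8S,9S)-8-(tert-butyldimethylsilyloxy)-7-methyl-9-[(2E,6E,10E)-3,7,11,15-tetramethylhexadeca-2,6,10,14-tetraen-1-yl]-1,4-dioxaspiro[4.5]dec-6-ene | CC(C)=CCC/C(C)=C/CC/C(C)=C/CC/C(C)=C/C[C@H]1CC2(OCCO2)C=C(C)[C@H]1O[Si](C)(C)C(C)(C)C | intermediate
14 | (8S,9S)-7-methyl-9-[(2E,6E,10E)-3,7,11,15-tetramethylhexadeca-2,6,10,14-tetraen-1-yl]-1,4-dioxaspiro[4.5]dec-6-en-8-ol | CC(C)=CCC/C(C)=C/CC/C(C)=C/CC/C(C)=C/C[C@H]1CC2(OCCO2)C=C(C)[C@H]1O | intermediate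
15 | (4S,5S)-4-hydroxy-3-methyl-5-[(2E,6E,10E)-3,7,11,15-tetramethylhexadeca-2,6,10,14-tetraen-1-yl]cyclohex-2-en-1-one | CC(C)=CCC/C(C)=C/CC/C(C)=C/CC/C(C)=C/C[C@H]1CC(=O)C=C(C)[C@H]1O | target

Total step count: 9. Longest linear sequence: 9 steps (1 → 15).

**Steps most likely to fail**

Step 4. Epimerisation at C-9 may be too slow relative to reduction of the slow-reacting enantiomer, so that the process degrades to a simple kinetic resolution, or the cis and facial selectivity may be insufficient. The fallback sets out from 3 and returns at 7, and sets C-9 by an auxiliary before the ketone is reduced. Condensation of 3 with RAMP (cyclohexane, reflux, molecular sieves) should give the RAMP hydrazone of 3 F1. Metalation with LDA and alkylation with 4 at −100 °C (RAMP-hydrazone alkylation, auxiliary control, sense taken from cyclohexanone hydrazones) should give the (9S)-prenylated RAMP hydrazone F2. Buffered cleavage (CuCl2, THF/H2O, pH 7) should release the (9S)-enantiomer of ketone 6 F3. L-Selectride in THF at −78 °C then delivers hydride anti to the 9-substituent and should give 7.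

Step 8. The allylbarium may undergo 1,3-metal shift or E/Z equilibration before it couples, attack may occur at the γ-position (SN2′), or homocoupling may consume the chloride. The fallback sets out from 11 and 10 and returns at 13, with a sulfone as removable activating group. 11 and sodium benzenesulfinate in DMF should give (2E,6E)-farnesyl phenyl sulfone F4. Deprotonation with n-BuLi (THF/HMPA, −78 °C) and alkylation with 10, which takes place at the α-carbon of allylic sulfones, should give the coupled allylic sulfone F5 as a mixture of epimers at the sulfonyl carbon. Palladium-catalysed hydride desulfonylation (PdCl2(dppp), LiBHEt3, THF, 0 °C) should remove the sulfonyl group without moving the olefin and give 13.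

Step 6. Oxidation may occur at the ring methyl, the new carbinol may be over-oxidised, or acidic selenium species may open the ketal. The fallback sets out from 3 and returns at 9, and builds the oxygenated E-olefin by metathesis instead of C–H oxidation. Alkylation of enolate 5 with allyl bromide should give the rac-9-allyl ketone F6. Hydrogenation as in step 4 should give the (8S,9S)-9-allyl alcohol F7, and silylation as in step 5 its silyl ether F8. Cross-metathesis with methacrolein (Hoveyda–Grubbs II, CH2Cl2, 40 °C), in which the ring olefin is inert, should give the (E)-enal F9. Luche reduction (NaBH4, CeCl3, MeOH, 0 °C) should give 9.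

**Further compounds**
F1 | step 4 | RAMP hydrazone of 3 | COC[C@H]1CCCN1N=C1CCC2(C=C1C)OCCO2
F2 | step 4 | (9S)-prenylated RAMP hydrazone | COC[C@H]1CCCN1N=C1C(C)=CC2(C[C@@H]1CC=C(C)C)OCCO2
F3 | step 4 | (9S)-7-methyl-9-(3-methylbut-2-en-1-yl)-1,4-dioxaspiro[4.5]dec-6-en-8-one | CC(C)=CC[C@H]1CC2(OCCO2)C=C(C)C1=O
F4 | step 8 | (2E,6E)-farnesyl phenyl sulfone | CC(C)=CCC/C(C)=C/CC/C(C)=C/CS(=O)(=O)c1ccccc1
F5 | step 8 | coupled allylic sulfone (epimers at the sulfonyl carbon) | CC(C)=CCC/C(C)=C/CC/C(C)=C/C(C/C(C)=C/C[C@H]1CC2(OCCO2)C=C(C)[C@H]1O[Si](C)(C)C(C)(C)C)S(=O)(=O)c1ccccc1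
F6 | step 6 | rac-9-allyl-7-methyl-1,4-dioxaspiro[4.5]dec-6-en-8-one | C=CCC1CC2(OCCO2)C=C(C)C1=O
F7 | step 6 | (8S,9S)-9-allyl-7-methyl-1,4-dioxaspiro[4.5]dec-6-en-8-ol | C=CC[C@H]1CC2(OCCO2)C=C(C)[C@H]1O
F8 | step 6 | tert-butyldimethylsilyl ether of F7 | C=CC[C@H]1CC2(OCCO2)C=C(C)[C@H]1O[Si](C)(C)C(C)(C)C
F9 | step 6 | (E)-4-[(8S,9S)-8-(tert-butyldimethylsilyloxy)-7-methyl-1,4-dioxaspiro[4.5]dec-6-en-9-yl]-2-methylbut-2-enal | O=C/C(C)=C/C[C@H]1CC2(OCCO2)C=C(C)[C@H]1O[Si](C)(C)C(C)(C)C
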